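All runs were generated by integration for substances that don't exist; noise was put on by code.

Read the last rows first.

| setting | Friday's | Saturday's | Tuesday's | Monday's | red | teal | violet |
|---|---|---|---|---|---|---|---|
| substrate | 0.20 M | 0.20 M | 0.20 M | 0.40 M | 0.20 M (fed, over 50 h) | 0.20 M | 0.20 M |
| coupling partner | 2 equiv | 1 equiv | 1.5 equiv | 2 equiv | 2.00 equiv | 2.00 equiv (fed, over 50 h) | 2.00 equiv |
| remark | run made earlier | run made earlier | run made earlier | run made earlier | all else is in the flask from the start; the feed brings no volume worth counting | all else is in the flask from the start; the feed brings no volume worth counting | everything together at the start |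
| time |  |  |  |  | 2.5 d | 2.5 d | 2.5 d |

| run | time / h | target / % | side product / % |
|---|---|---|---|
| Friday's | 3.00 | 2.4 | 37.7 |
| Friday's | 5.00 | 6.4 | 43.6 |
| Friday's | 10.0 | 13.3 | 51.5 |
| Friday's | 20.0 | 20.8 | 52.8 |
| Friday's | 40.0 | 28.1 | 51.6 |
| Saturday's | 4.00 | 2.8 | 41.6 |
| Saturday's | 12.0 | 12.1 | 53.7 |
| Saturday's | 20.0 | 16.7 | 53.6 |
| Saturday's | 30.0 | 21.5 | 52.3 |
| Saturday's | 50.0 | 24.4 | 54.7 |
| Tuesday's | 10.0 | 12.9 | 50.8 |
| Tuesday's | 20.0 | 20.3 | 52.8 |
| Tuesday's | 30.0 | 24.8 | 53.9 |
| Tuesday's | 40.0 | 26.2 | 54.1 |
| Tuesday's | 50.0 | 26.5 | 55.2 |
| Monday's | 4.00 | 8.4 | 37.8 |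
| Monday's | 12.0 | 19.5 | 50.4 |
| Monday's | 20.0 | 23.8 | 50.6 |
| Monday's | 30.0 | 25.7 | 50.9 |
| Monday's | 50.0 | 29.7 | 52.1 |

(each reading ± 1 percentage point)

* the flask that comes out highest in share of target in target plus side product, or "all alike" when all lie within 1.5 percentage points (red / teal / violet / all alike)
* share of target in target plus side product at the end, red
* share of target in target plus side product at the end, teal
* share of target in target plus side product at the end, violet

- what was read earlier has a scatter of 1 percentage point, one standard deviation

You will see that the side product stops rising early and then hardly moves: it ends at 51.6 % in Friday's run and at 54.7 % in Saturday's. What isn't side product is the room that target can fill, so, with the side product held, the share of target in target plus side product (the selectivity) depends on how full that room gets. Friday's last row gives 0.581. Call this the arrival fraction: target divided by one minus side product, both as fractions of the charge.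

Now go down the rows. Saturday, with half of Friday's partner, reads 0.539. Tuesday reads 0.592. Monday, at twice the substrate concentration and Friday's equivalents, reads 0.620. Friday's last row stands at 40.0 h and the others at 50.0 h, and each reading scatters by 1 percentage point, so these fractions, which span 0.0810, are readings and not sharp values.

My own reckoning follows. Violet repeats Friday, so I expect a share near 35.3 %. Red's last substrate has 10.0 h to react, and Friday's row at that age shows an arrival of 0.274, lower than its last row; that speaks for the last portion of the feed, not the whole of it, but it leads me to put red below violet. Teal has received Saturday's whole partner charge by 25.0 h, so I would not put it below Saturday's share of 30.8 %.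

The forecast named violet, with red 20 %, teal 29 % and violet 36 %, holding that the falling rate “looks like a dying catalyst”. Its teal stands lower than the share I gave as my floor for teal.

The flasks put teal highest: red 21.2 %, teal 38.9 %, violet 35.7 %.

    substrate → side product (k = 5.43 × 10⁻⁵ /s)
    substrate + coupling partner → intermediate A (k = 1.81 × 10⁻⁵ /M/s)
    substrate → intermediate B (k = 4.25 × 10⁻⁵ /s)
    coupling partner + intermediate B → target (k = 8.26 × 10⁻⁵ /M/s)
    intermediate A → intermediate C (k = 2.19 × 10⁻⁵ /s)
    coupling partner + intermediate C ⇌ intermediate D (K = 2.80 /M, k = 1.47 × 10⁻⁴ /M/s)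
    2 coupling partner → self-condensation product (k = 5.65 × 10⁻⁵ /M/s)

Teal's arrival fraction at 2.50 d is 0.808, higher than the 0.581 read in Friday's run at 40.0 h. After half of the time, 1.25 d, teal's step from substrate to intermediate B has >99.9 % of its turnover behind it, but its self-condensation has 33 %. At that moment teal holds 0.0413 M of self-condensation product, less than violet's 0.143 M. The neighbour flask, teal with 8.00 equiv of partner, ends with 42.5 % target and 55.3 % side product, an arrival fraction of 0.951.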